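(The data stem from a simulated flask with constants of no real substance; scatter was added.)

Litres per mole per minute is the unit I would reckon in for your quick number on teal. Your hunch was that the protic impurity does not take all the incoming ligand before the starting complex sees any.

| flask | starting complex | incoming ligand | protic impurity | remark | time |
|---|---|---|---|---|---|
| Saturday's | 10 mM | 0.82 equiv | 10 mM | run made earlier |  |
| Friday's | 10 mM | 1.9 equiv | 10 mM | run made earlier |  |
| Monday's | 10 mM | 3.2 equiv | 10 mM | run made earlier |  |
| teal | 10 mM | 4.00 equiv | 10.0 mM |  | 80 min |
| green | 10 mM | 2.00 equiv | 10.0 mM |  | 80 min |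
| ochre | 10 mM | 0.800 equiv | 10.0 mM |  | 80 min |

| run | time / min | complex with one exchanged / % | starting complex / % |
|---|---|---|---|
| Saturday's | 12.0 | 3.7 | 96.4 |
| Saturday's | 25.0 | 6.3 | 94.8 |
| Saturday's | 30.0 | 7.0 | 93.9 |
| Saturday's | 50.0 | 10.8 | 88.5 |
| Saturday's | 60.0 | 10.7 | 88.2 |
| Friday's | 12.0 | 7.2 | 93.0 |
| Friday's | 25.0 | 13.4 | 87.4 |
| Friday's | 30.0 | 15.3 | 83.9 |
| Friday's | 50.0 | 21.5 | 77.3 |
| Friday's | 60.0 | 24.2 | 73.6 |
| Monday's | 5.00 | 6.1 | 94.5 |
| Monday's | 8.00 | 9.2 | 91.7 |
| Monday's | 15.0 | 15.1 | 85.4 |
| Monday's | 30.0 | 24.8 | 73.6 |
| Monday's | 60.0 | 40.6 | 59.8 |

(scatter of a reading: 0.5 percentage points)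

- reactions considered so far: protic impurity + incoming ligand -> quenched reagent; complex with one exchanged + incoming ligand <-> leaving ligand + complex with two exchanged; starting complex + incoming ligand <-> leaving ligand + complex with one exchanged; complex with three exchanged + incoming ligand <-> leaving ligand + complex with four exchanged; complex with two exchanged + incoming ligand <-> leaving ligand + complex with three exchanged; incoming ligand <-> dormant form

- which of these holds the largest part of the starting complex at the end of teal (complex with three exchanged / complex with one exchanged / starting complex / complex with four exchanged / complex with two exchanged)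
- which of these holds the largest part of the starting complex at the end of green (complex with three exchanged / complex with one exchanged / starting complex / complex with four exchanged / complex with two exchanged)
- which of these holds the largest part of the starting complex at the end of ochre (complex with three exchanged / complex with one exchanged / starting complex / complex with four exchanged / complex with two exchanged)
- final complex with one exchanged in teal, as a percentage of the starting complex charged

The readings bear your hunch out. Saturday's run charged 8.20 mM of ligand, less than its 10 mM of impurity, and still showed 10.7% of complex with one exchanged at 60.0 min. In Monday's last readings the starting complex and the complex with one exchanged sum to 100%, so these runs show the first exchange.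

I would therefore reckon the loss of starting complex against charged [incoming ligand], since the readings do not show free [incoming ligand]. My carried quantity is the charge constant: ln(charged over remaining [starting complex]), divided by charged [incoming ligand] and by time. It is an average over the run, a working figure and not the rate constant of a step.

Monday's: ln(1/59.8%) / (32.0 mM × 60.0 min) = 0.268 L mol⁻¹ min⁻¹

Friday's: 0.269 L mol⁻¹ min⁻¹

Saturday's: 0.255 L mol⁻¹ min⁻¹

Saturday's value rests on the smallest loss, so I carry Monday's to teal:

0.268 L mol⁻¹ min⁻¹ × 40.0 mM × 80 min = 0.857

starting complex left = exp(−0.857) = 42.4%

Reading the rest as complex with one exchanged, I commit to 57.6% of it in teal. The same line leaves 65.2% of starting complex in green and 84.2% in ochre.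

The forecast gives complex with one exchanged for teal, starting complex for green and starting complex for ochre, with 55% in teal (range 47% to 62%). That is below my figure, on its reading that “ligand is lost slowly”.

    protic impurity + incoming ligand → quenched reagent (k = 1.81 L mol⁻¹ min⁻¹)
    complex with one exchanged + incoming ligand ⇌ leaving ligand + complex with two exchanged (K = 0.400, k = 0.0249 L mol⁻¹ min⁻¹)
    starting complex + incoming ligand ⇌ leaving ligand + complex with one exchanged (K = 7.31, k = 0.598 L mol⁻¹ min⁻¹)
    complex with three exchanged + incoming ligand ⇌ leaving ligand + complex with four exchanged (K = 7.50, k = 0.747 L mol⁻¹ min⁻¹)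
    complex with two exchanged + incoming ligand ⇌ leaving ligand + complex with three exchanged (K = 1.40, k = 0.260 L mol⁻¹ min⁻¹)
    incoming ligand ⇌ dormant form (K = 0.683, k = 0.361 min⁻¹)

Teal ends with 55.4% of complex with one exchanged and 43.5% of starting complex, while starting complex leads green at 68.1% and ochre at 86.7%, as the forecast said. The second exchange has 0.042 of the first's rate constant. Teal holds 0.991% of complex with two exchanged, against 9.17% if the uptake were spread by chance over 4 like sites. Teal's own loss reads 0.260 L mol⁻¹ min⁻¹, against 0.268 L mol⁻¹ min⁻¹. With 2.40 equiv in place of 4.00 equiv, 0.268 L mol⁻¹ min⁻¹ leaves 59.8% of starting complex, and that neighbour of teal holds 62.5%, so starting complex leads there, over 37.1% of complex with one exchanged.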